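**Plan**

Numbering follows the labdane skeleton: decalin C1–C10, chain C11–C15, C19 = the oxygenated carbon on C4, C20 = the methyl on C10.
Cuts: C11–C12 (chain to bicycle), C9=C11 (back to a C9 ketone), then C1–C10 and C4–C5 in one operation; C6 is carried as a carbonyl and removed, C2 as a silyl enol ether and reduced last.
Feature used: ring B, with methyls on C8 and C10 and with C6 and C9 able to start as carbonyls, is the symmetric 2,6-dimethyl-1,4-benzoquinone; ring A, with oxygen on C2 and the quaternary C4, is a 2-silyloxy diene with a fully substituted terminus.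
Forward: ring B is bought as the quinone, ring A is closed onto it by a catalytic asymmetric Diels–Alder reaction, ring B is trimmed (C6 deoxygenated, C9 methylenated and hydroborated), the C12–C15 unit is joined at C11, then C19 and C2 are adjusted.
Stereochemistry: C10 and C4 from the cycloaddition (catalyst face control, endo transition state, Z diene); C5 by epimerisation next to the C6 ketone; C9 by hydroboration anti to C20; C13 from methyl hydrogen (R)-3-methylglutarate; C2 by ketyl (thermodynamic) reduction.

Key step: step 5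

Assumption: the oxazaborolidinium ion made from (S)-diphenylprolinol is taken to expose the quinone face that leads to the adduct as drawn (binding at the C6 carbonyl with the C5–H contact); should the sense be opposite, the catalyst from (R)-diphenylprolinol is used.

**Route**

Step 1
Reactants: 1 4-methylfuran-2(5H)-one
Product: 2 (Z)-4-hydroxy-N-methoxy-N,3-dimethylbut-2-enamide
Conditions: MeNH(OMe)·HCl, Me3Al, CH2Cl2, 0 °C → rt; Rochelle salt work-up, crude product used at once
Reagents that add atoms: N,O-dimethylhydroxylamine hydrochloride (CNOC.Cl)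
Why: Aluminium-amide aminolysis of the lactone (Weinreb amide formation) opens the butenolide at the acyl carbon and keeps the ring-derived Z geometry, so CH2OH stays cis to the carbonyl.

Step 2
Reactants: 2 (Z)-4-hydroxy-N-methoxy-N,3-dimethylbut-2-enamide
Product: 3 (Z)-4-(tert-butyldimethylsilyloxy)-N-methoxy-N,3-dimethylbut-2-enamide
Conditions: TBSCl, imidazole, DMF, 0 °C → rt
Reagents that add atoms: tert-butyldimethylsilyl chloride (CC(C)(C)[Si](C)(C)Cl)
Why: Imidazole-promoted silylation of the primary allylic alcohol blocks relactonisation, and a silyl ether is a poor ligand for the boron catalyst of step 5.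

Step 3
Reactants: 3 (Z)-4-(tert-butyldimethylsilyloxy)-N-methoxy-N,3-dimethylbut-2-enamide
Product: 4 (Z)-5-(tert-butyldimethylsilyloxy)-4-methylpent-3-en-2-one
Conditions: MeMgBr, THF, −20 → 0 °C; cold 0.5 M HCl
Reagents that add atoms: methylmagnesium bromide (C[Mg]Br)
Why: Grignard addition to a Weinreb amide stops at the chelated tetrahedral adduct, so the methyl ketone should form on hydrolysis with the Z alkene untouched.

Step 4
Reactants: 4 (Z)-5-(tert-butyldimethylsilyloxy)-4-methylpent-3-en-2-one
Product: 5 (2Z)-1-(tert-butyldimethylsilyloxy)-2-methyl-4-(triisopropylsilyloxy)penta-2,4-diene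
Conditions: TIPSOTf, Et3N, CH2Cl2, 0 °C
Reagents that add atoms: triisopropylsilyl trifluoromethanesulfonate (CC(C)[Si](C(C)C)(C(C)C)OS(=O)(=O)C(F)(F)F)
Why: Soft enolisation (silyl triflate and amine) silylates oxygen and removes a proton from the acetyl methyl, the standard route from β,β-disubstituted enones to cross-conjugated 2-silyloxy dienes; the C3=C4 geometry is not involved.

Step 5
Reactants: 5 (2Z)-1-(tert-butyldimethylsilyloxy)-2-methyl-4-(triisopropylsilyloxy)penta-2,4-diene; 6 2,6-dimethyl-1,4-benzoquinone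
Product: 7 cis-fused adduct (ring A: C2=C3 triisopropylsilyl enol ether, C4 with methyl and CH2OTBS; ring B: C10 methyl, C6 and C9 ketones, C7=C8 with 8-methyl; CH2OTBS, C20 and H5 on one face)
Conditions: oxazaborolidine C24H24BNO (from (S)-diphenylprolinol and o-tolylboroxine)·HNTf2 (20 mol%), CH2Cl2, −78 → −40 °C
Reagents that add atoms: none
Why: The protonated oxazaborolidine binds the quinone carbonyl that is flanked by two C–H (the future C6), which makes the methyl-bearing C10 the electrophilic β-carbon; the CH2 terminus of the silyloxy diene (C1) attacks it and C4 then bonds to C5, either as one asynchronous [4+2] event or as a Mukaiyama–Michael/Michael pair with the same result. The closest known reaction type is the oxazaborolidinium-catalysed Diels–Alder reaction of alkylbenzoquinones with 2-triisopropylsilyloxy dienes, supported by acid-promoted cycloadditions of 4,4-disubstituted 2-silyloxy dienes to hindered enones. Ring A closes by the suprafacial [4+2] mode, both new bonds lying on one face of each partner. C10 is set by the catalyst, which shields one face of the bound quinone; C5 follows from suprafacial addition (cis fusion); C4 follows from the carbonyl-endo transition state together with the Z geometry, which puts the inside CH2OTBS group cis to the C10 methyl. The step needs regio-, endo- and facial selectivity: regiochemistry comes from the 2-silyloxy polarisation and the single unhindered carbonyl, site selectivity is no issue because the two quinone alkenes are equivalent, and the facial choice rests on the catalyst.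

Step 6
Reactants: 7 cis-fused adduct
Product: 8 trans-fused ene-dione (C5 epimer of 7; H5 trans to C20)
Conditions: DBU (0.3 equiv), CH2Cl2, 0 °C → rt
Reagents that add atoms: none
Why: Enolisation toward C5 (epimerisation α to the C6 ketone, the only enolisable ring-fusion position since C10 is quaternary) should give the trans-fused isomer, favoured thermodynamically as in 6-oxo decalins of this type and kinetically by protonation anti to C20 and the axial C19 group.

Step 7
Reactants: 8 trans-fused ene-dione
Product: 9 6-hydroxy-7-en-9-one (hydroxyl expected cis to C20)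
Conditions: NaBH4, CeCl3·7H2O, MeOH/CH2Cl2, −78 °C
Reagents that add atoms: none
Why: Luche reduction is a 1,2-reduction and should select the C6 carbonyl because C9 is flanked by quaternary C10 and the C8 methyl; hydride is expected anti to C20, and the new C6 centre is removed in step 9.

Step 8
Reactants: 9 6-hydroxy-7-en-9-one
Product: 10 6-acetoxy-7-en-9-one
Conditions: Ac2O, DMAP, Et3N, CH2Cl2, rt → 40 °C
Reagents that add atoms: acetic anhydride (CC(=O)OC(C)=O)
Why: DMAP-catalysed acylation, the usual method for hindered secondary alcohols, turns the pseudo-axial 6-hydroxyl into a leaving group aligned with the enone π system.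

Step 9
Reactants: 10 6-acetoxy-7-en-9-one
Product: 12 7-en-9-one (C6 now CH2; trans-fused), via deconjugated 6-en-9-one 11 (not isolated)
Conditions: SmI2, THF/MeOH, −78 °C; then DBU, CH2Cl2, rt
Reagents that add atoms: none
Why: SmI2 reduces the enone to its ketyl, which expels the γ-acetate (vinylogous α-acyloxy ketone cleavage); the dienolate is protonated at C8 and DBU returns the alkene to conjugation, so the C7=C8 position is dictated by the C9 carbonyl.

Step 10
Reactants: 12 7-en-9-one
Product: 13 7,9(11)-diene (exocyclic C9=CH2)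
Conditions: Ph3PCH3Br, KN(SiMe3)2, toluene/THF, 0 → 80 °C
Reagents that add atoms: methyltriphenylphosphonium bromide (C[P+](c1ccccc1)(c1ccccc1)c1ccccc1.[Br-])
Why: Wittig methylenation with the small non-stabilised ylide at elevated temperature is the standard answer to a ketone next to a quaternary ring carbon; no stereocentre is formed.

Step 11
Reactants: 13 7,9(11)-diene
Product: 15 7-en-11-ol (C9–CH2OH equatorial; H9 trans to C20), via B-alkyl-9-borabicyclononane 14 (not isolated)
Conditions: 9-BBN, THF, rt → 50 °C; then NaOH, H2O2, 0 °C → rt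
Reagents that add atoms: hydrogen peroxide (OO)
Why: Hydroboration–oxidation: 9-BBN adds boron to the terminal carbon of the exocyclic alkene from the face opposite the axial C10 methyl, so H9 ends trans to C20, as with exocyclic alkenes next to an angular methyl in decalins; the trisubstituted ring alkene and the hindered enol ether react far more slowly.

Step 12
Reactants: 15 7-en-11-ol
Product: 16 11-iodide
Conditions: PPh3, imidazole, I2, CH2Cl2, 0 °C → rt
Reagents that add atoms: iodine (II)
Why: Appel-type iodination of the primary alcohol; with PPh3 in slight excess over iodine no free electrophilic iodine remains to attack the enol ether or the alkene.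

Step 13
Reactants: 17 methyl hydrogen (R)-3-methylglutarate
Product: 18 methyl (S)-4-iodo-3-methylbutanoate
Conditions: PhI(OAc)2, I2, CH2Cl2, visible light, reflux
Reagents that add atoms: iodine (II)
Why: Radical iododecarboxylation (Hunsdiecker-type, through the acyl hypoiodite) replaces CO2H by iodine one carbon away from the stereocentre, which is untouched; the descriptor changes from R to S only because the priorities change.

Step 14
Reactants: 16 11-iodide; 18 methyl (S)-4-iodo-3-methylbutanoate
Product: 20 methyl ester of the full C1–C20 skeleton (C2 silyl enol ether and C19 silyl ether intact), via C11 alkylzinc iodide 19 (not isolated)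
Conditions: Zn, LiCl, THF, 45 °C; then 18, Pd2(dba)3, P(c-C5H9)3, N-methylimidazole, THF/NMP, 80 °C
Reagents that add atoms: none
Why: Zinc inserts into the C11–I bond and the alkylzinc iodide is joined to the less hindered primary iodide 18 in an alkyl–alkyl Negishi coupling; the electron-rich trialkylphosphine on zerovalent palladium favours oxidative addition over β-hydride elimination, and ester, silyl groups and alkenes are tolerated, so C13 is carried in unchanged.

Step 15
Reactants: 20 methyl ester
Product: 22 19-hydroxy-2-oxo acid (in equilibrium with its 2,19-hemiketal), via lithium carboxylate 21 (not isolated)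
Conditions: LiOH, THF/H2O, rt; then 1 M HCl, THF, rt
Reagents that add atoms: lithium hydroxide ([Li+].[OH-])
Why: Saponification of the methyl ester, then aqueous acid hydrolyses the silyl enol ether to the C2 ketone and the primary silyl ether to the C19 alcohol; the isolated trisubstituted alkene should be stable to dilute acid at room temperature.

Step 16
Reactants: 22 19-hydroxy-2-oxo acid
Product: 23 19-acetoxy-2-oxo acid
Conditions: Ac2O, pyridine, DMAP (cat.), CH2Cl2, 0 °C → rt; aq. NaHCO3
Reagents that add atoms: acetic anhydride (CC(=O)OC(C)=O)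
Why: Acetylation of the only free hydroxyl drains the hemiketal equilibrium through the open form; the ketone is inert and the mixed anhydride of the acid is hydrolysed in the bicarbonate work-up.

Step 17
Reactants: 23 19-acetoxy-2-oxo acid
Product: 24 target, (3R)-5-[(1R,4aS,5R,7S,8aS)-5-(acetoxymethyl)-7-hydroxy-2,5,8a-trimethyl-1,4,4a,5,6,7,8,8a-octahydronaphthalen-1-yl]-3-methylpentanoic acid
Conditions: SmI2, H2O, Et3N, THF, 0 °C, short reaction time
Reagents that add atoms: none
Why: Electron-transfer (ketyl) reduction by SmI2 follows the course of dissolving-metal reductions: the oxygen settles equatorial, away from the axial C19 and C20 groups, and C2 is protonated axially to give the equatorial alcohol, whereas hydride reagents would enter from the open equatorial side; acetate, carboxylate and alkene are reduced far more slowly than the ketone.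

**Compound list**

1 | 4-methylfuran-2(5H)-one | CC1=CC(=O)OC1 | starting material
2 | (Z)-4-hydroxy-N-methoxy-N,3-dimethylbut-2-enamide | CON(C)C(=O)/C=C(\CO)C | intermediate
3 | (Z)-4-(tert-butyldimethylsilyloxy)-N-methoxy-N,3-dimethylbut-2-enamide | CON(C)C(=O)/C=C(\CO[Si](C)(C)C(C)(C)C)C | intermediate
4 | (Z)-5-(tert-butyldimethylsilyloxy)-4-methylpent-3-en-2-one | CC(=O)/C=C(\CO[Si](C)(C)C(C)(C)C)C | intermediate
5 | (2Z)-1-(tert-butyldimethylsilyloxy)-2-methyl-4-(triisopropylsilyloxy)penta-2,4-diene | C=C(O[Si](C(C)C)(C(C)C)C(C)C)/C=C(\CO[Si](C)(C)C(C)(C)C)C | intermediate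
6 | 2,6-dimethyl-1,4-benzoquinone | CC1=CC(=O)C=C(C)C1=O | starting material
7 | cis-fused adduct: 5-[(tert-butyldimethylsilyloxy)methyl]-2,5,8a-trimethyl-7-(triisopropylsilyloxy)-4a,5,8,8a-tetrahydronaphthalene-1,4-dione, CH2OTBS, 8a-methyl and H4a on one face | CC(C)(C)[Si](C)(C)OC[C@]1(C)C=C(O[Si](C(C)C)(C(C)C)C(C)C)C[C@@]2(C)C(=O)C(C)=CC(=O)[C@@H]12 | intermediate
8 | trans-fused ene-dione (C5 epimer of 7) | CC(C)(C)[Si](C)(C)OC[C@]1(C)C=C(O[Si](C(C)C)(C(C)C)C(C)C)C[C@@]2(C)C(=O)C(C)=CC(=O)[C@H]12 | intermediate
9 | 6-hydroxy-7-en-9-one, hydroxyl cis to C20 | CC(C)(C)[Si](C)(C)OC[C@]1(C)C=C(O[Si](C(C)C)(C(C)C)C(C)C)C[C@@]2(C)C(=O)C(C)=C[C@H](O)[C@H]12 | intermediate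
10 | 6-acetoxy-7-en-9-one | CC(C)(C)[Si](C)(C)OC[C@]1(C)C=C(O[Si](C(C)C)(C(C)C)C(C)C)C[C@@]2(C)C(=O)C(C)=C[C@H](OC(C)=O)[C@H]12 | intermediate
11 | deconjugated 6-en-9-one (H on C8, both C8 epimers) | CC(C)(C)[Si](C)(C)OC[C@]1(C)C=C(O[Si](C(C)C)(C(C)C)C(C)C)C[C@@]2(C)C(=O)C(C)C=C[C@H]12 | intermediate (not isolated)
12 | trans-fused 7-en-9-one | CC(C)(C)[Si](C)(C)OC[C@]1(C)C=C(O[Si](C(C)C)(C(C)C)C(C)C)C[C@@]2(C)C(=O)C(C)=CC[C@H]12 | intermediate
13 | 7,9(11)-diene | CC(C)(C)[Si](C)(C)OC[C@]1(C)C=C(O[Si](C(C)C)(C(C)C)C(C)C)C[C@@]2(C)C(=C)C(C)=CC[C@H]12 | intermediate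
14 | B-(C11-alkyl)-9-borabicyclo[3.3.1]nonane, H9 trans to C20 | CC(C)(C)[Si](C)(C)OC[C@]1(C)C=C(O[Si](C(C)C)(C(C)C)C(C)C)C[C@@]2(C)[C@H](CB3C4CCCC3CCC4)C(C)=CC[C@H]12 | intermediate (not isolated)
15 | 7-en-11-ol | CC(C)(C)[Si](C)(C)OC[C@]1(C)C=C(O[Si](C(C)C)(C(C)C)C(C)C)C[C@@]2(C)[C@H](CO)C(C)=CC[C@H]12 | intermediate
16 | 11-iodide | CC(C)(C)[Si](C)(C)OC[C@]1(C)C=C(O[Si](C(C)C)(C(C)C)C(C)C)C[C@@]2(C)[C@H](CI)C(C)=CC[C@H]12 | intermediate
17 | methyl hydrogen (R)-3-methylglutarate | COC(=O)C[C@H](C)CC(=O)O | starting material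
18 | methyl (S)-4-iodo-3-methylbutanoate | COC(=O)C[C@H](C)CI | intermediate
19 | C11 alkylzinc iodide | CC(C)(C)[Si](C)(C)OC[C@]1(C)C=C(O[Si](C(C)C)(C(C)C)C(C)C)C[C@@]2(C)[C@H](C[Zn]I)C(C)=CC[C@H]12 | intermediate (not isolated)
20 | methyl (13R)-19-(tert-butyldimethylsilyloxy)-2-(triisopropylsilyloxy)labda-2,7-dien-15-oate (configuration as in 24) | CC(C)(C)[Si](C)(C)OC[C@]1(C)C=C(O[Si](C(C)C)(C(C)C)C(C)C)C[C@@]2(C)[C@H](CC[C@@H](C)CC(=O)OC)C(C)=CC[C@H]12 | intermediate
21 | lithium carboxylate of 20 | CC(C)(C)[Si](C)(C)OC[C@]1(C)C=C(O[Si](C(C)C)(C(C)C)C(C)C)C[C@@]2(C)[C@H](CC[C@@H](C)CC(=O)[O-])C(C)=CC[C@H]12.[Li+] | intermediate (not isolated)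
22 | 19-hydroxy-2-oxolabd-7-en-15-oic acid (with its 2,19-hemiketal) | OC[C@]1(C)CC(=O)C[C@@]2(C)[C@H](CC[C@@H](C)CC(=O)O)C(C)=CC[C@H]12 | intermediate
23 | 19-acetoxy-2-oxolabd-7-en-15-oic acid | CC(=O)OC[C@]1(C)CC(=O)C[C@@]2(C)[C@H](CC[C@@H](C)CC(=O)O)C(C)=CC[C@H]12 | intermediate
24 | CNP0162900.1, 19-acetoxy-2-hydroxylabd-7-en-15-oic acid of the ent-labdane series, 2-hydroxyl equatorial (2S,4R,5S,9R,10S,13R) | CC(=O)OC[C@]1(C)C[C@@H](O)C[C@@]2(C)[C@H](CC[C@@H](C)CC(=O)O)C(C)=CC[C@H]12 | target

**Count and risks**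

Total steps: 17. Longest linear sequence: 16 (steps 1–12 and 14–17); the side-chain branch is step 13.

Steps most likely to fail:

Step 5. The Z-configured, fully substituted diene terminus may react so slowly that uncatalysed or stepwise addition competes, eroding facial selectivity and the endo relationship. Fallback, setting out from 5 and 6 and returning at 12: the cycloaddition is run with the achiral acid HNTf2 (CH2Cl2, −40 °C) to give the racemic cis adduct F1. DBU and Luche reduction, as in steps 6 and 7, give the racemic trans ene-dione F2 and the racemic 6-hydroxy enone F3. Acylation with (1S)-camphanic chloride (DMAP, Et3N) gives the camphanate of 9 F4 and the camphanate of the enantiomer of 9 F5, which are separated by chromatography or crystallisation. F4 is cleaved with SmI2 and isomerised with DBU exactly as acetate 10, which gives enone 12 as a single enantiomer.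

Step 14. Transmetalation of the β-branched C11 zinc reagent may be slow, so that protodezincation or β-hydride elimination at palladium outruns coupling. Fallback, setting out from 18 and 16 and returning at 22: ester 18 is reduced with i-Bu2AlH (−78 °C) to (S)-4-iodo-3-methylbutanal F6, which is protected as (S)-4-iodo-1,1-dimethoxy-3-methylbutane F7 (HC(OMe)3, MeOH, cat. TsOH). Magnesium converts F7 into the Grignard reagent F8. Copper-catalysed Grignard cross-coupling (Li2CuCl4, THF, −20 → 0 °C) with iodide 16 gives the coupled dimethyl acetal F9. Aqueous 1 M HCl in THF unmasks aldehyde, C2 ketone and C19 alcohol to give the keto hydroxy aldehyde F10, and Pinnick oxidation (NaClO2, NaH2PO4, 2-methyl-2-butene) gives acid 22.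

Step 17. Thermodynamic control at C2 may be incomplete (protonation of the ketyl from the open face, leading to the axial alcohol), or electron transfer to the acetate may compete. Fallback, setting out from 21 (step 15 stopped after the saponification) and returning at 24: buffered fluoride (Bu4NF, AcOH, THF, 0 °C) cleaves only the silyl enol ether and gives the keto acid silyl ether F11. Lithium in liquid ammonia (THF, t-BuOH, −78 °C), which leaves carboxylate, silyl ether and the isolated alkene alone, gives the equatorial 2-hydroxy acid F12. Allyl chloroformate (pyridine, DMAP) converts the hydroxyl into its allyl carbonate and, through the mixed anhydride, the acid into its allyl ester, giving the allyl carbonate allyl ester F13. HF·pyridine frees the C19 alcohol F14, and Ac2O/pyridine gives the C19 acetate F15. Pd(PPh3)4 with morpholine removes both allyl groups and gives 24.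

**Further compounds**

F1 | step 5 | racemic cis adduct (7 with its enantiomer) | CC(C)(C)[Si](C)(C)OC[C@]1(C)C=C(O[Si](C(C)C)(C(C)C)C(C)C)C[C@@]2(C)C(=O)C(C)=CC(=O)[C@@H]12.CC(C)(C)[Si](C)(C)OC[C@@]1(C)C=C(O[Si](C(C)C)(C(C)C)C(C)C)C[C@]2(C)C(=O)C(C)=CC(=O)[C@H]12
F2 | step 5 | racemic trans ene-dione (8 with its enantiomer) | CC(C)(C)[Si](C)(C)OC[C@]1(C)C=C(O[Si](C(C)C)(C(C)C)C(C)C)C[C@@]2(C)C(=O)C(C)=CC(=O)[C@H]12.CC(C)(C)[Si](C)(C)OC[C@@]1(C)C=C(O[Si](C(C)C)(C(C)C)C(C)C)C[C@]2(C)C(=O)C(C)=CC(=O)[C@@H]12
F3 | step 5 | racemic 6-hydroxy enone (9 with its enantiomer) | CC(C)(C)[Si](C)(C)OC[C@]1(C)C=C(O[Si](C(C)C)(C(C)C)C(C)C)C[C@@]2(C)C(=O)C(C)=C[C@H](O)[C@H]12.CC(C)(C)[Si](C)(C)OC[C@@]1(C)C=C(O[Si](C(C)C)(C(C)C)C(C)C)C[C@]2(C)C(=O)C(C)=C[C@@H](O)[C@@H]12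
F4 | step 5 | (1S)-camphanate of 9 | CC(C)(C)[Si](C)(C)OC[C@]1(C)C=C(O[Si](C(C)C)(C(C)C)C(C)C)C[C@@]2(C)C(=O)C(C)=C[C@H](OC(=O)[C@@]34CC[C@@](C)(C(=O)O3)C4(C)C)[C@H]12
F5 | step 5 | (1S)-camphanate of the enantiomer of 9 | CC(C)(C)[Si](C)(C)OC[C@@]1(C)C=C(O[Si](C(C)C)(C(C)C)C(C)C)C[C@]2(C)C(=O)C(C)=C[C@@H](OC(=O)[C@@]34CC[C@@](C)(C(=O)O3)C4(C)C)[C@@H]12
F6 | step 14 | (S)-4-iodo-3-methylbutanal | O=CC[C@H](C)CI
F7 | step 14 | (S)-4-iodo-1,1-dimethoxy-3-methylbutane | COC(OC)C[C@H](C)CI
F8 | step 14 | (S)-(4,4-dimethoxy-2-methylbutyl)magnesium iodide | COC(OC)C[C@H](C)C[Mg]I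
F9 | step 14 | coupled dimethyl acetal (C15 as CH(OMe)2, silyl groups intact) | CC(C)(C)[Si](C)(C)OC[C@]1(C)C=C(O[Si](C(C)C)(C(C)C)C(C)C)C[C@@]2(C)[C@H](CC[C@@H](C)CC(OC)OC)C(C)=CC[C@H]12
F10 | step 14 | 19-hydroxy-2-oxolabd-7-en-15-al | OC[C@]1(C)CC(=O)C[C@@]2(C)[C@H](CC[C@@H](C)CC=O)C(C)=CC[C@H]12
F11 | step 17 | 19-(tert-butyldimethylsilyloxy)-2-oxolabd-7-en-15-oic acid | CC(C)(C)[Si](C)(C)OC[C@]1(C)CC(=O)C[C@@]2(C)[C@H](CC[C@@H](C)CC(=O)O)C(C)=CC[C@H]12
F12 | step 17 | 19-(tert-butyldimethylsilyloxy)-2-hydroxylabd-7-en-15-oic acid, hydroxyl equatorial | CC(C)(C)[Si](C)(C)OC[C@]1(C)C[C@@H](O)C[C@@]2(C)[C@H](CC[C@@H](C)CC(=O)O)C(C)=CC[C@H]12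
F13 | step 17 | allyl ester with 2-O-allyloxycarbonyl and 19-O-silyl groups | CC(C)(C)[Si](C)(C)OC[C@]1(C)C[C@@H](OC(=O)OCC=C)C[C@@]2(C)[C@H](CC[C@@H](C)CC(=O)OCC=C)C(C)=CC[C@H]12
F14 | step 17 | allyl ester with 2-O-allyloxycarbonyl group and free 19-hydroxyl | OC[C@]1(C)C[C@@H](OC(=O)OCC=C)C[C@@]2(C)[C@H](CC[C@@H](C)CC(=O)OCC=C)C(C)=CC[C@H]12
F15 | step 17 | allyl ester with 2-O-allyloxycarbonyl group and 19-acetate | CC(=O)OC[C@]1(C)C[C@@H](OC(=O)OCC=C)C[C@@]2(C)[C@H](CC[C@@H](C)CC(=O)OCC=C)C(C)=CC[C@H]12
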